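Target and side product together make 100% of the substrate charged at the first beta reading and 101% at the last, so we take their sum as the invariant. We also suppose that target takes one reagent and side product two, so the readings show how much reagent remains.

| flask | substrate | reagent | remark | time |
|---|---|---|---|---|
| beta | 0.013 M | 0.036 M (fed, over 15 s) | run made earlier |  |
| gamma | 0.030 M | 0.036 M (fed, over 15 s) | run made earlier |  |
| flask | 0.020 M | 0.0360 M (fed, over 15 s) |  | 5.0 min |

- beta (time / min: target / %, side product / %): 0.417: 65.7, 34.6; 1.33: 65.8, 35.7; 2.50: 66.0, 34.1; 4.00: 65.6, 33.8; 5.00: 65.9, 34.7
- gamma (time / min: target / %, side product / %): 0.417: 65.7, 20.2; 1.33: 74.6, 21.0; 2.50: 76.0, 21.3; 4.00: 75.6, 21.9; 5.00: 76.8, 21.0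

(standard deviation of a reading: 0.5 percentage points)

- the numbers in the tables scatter with a standard deviation of 0.5 percentage points
- a reading or a percentage of target counts all its forms, free or not

- target at 5.0 min, in percent of the substrate charged
- side product at 5.0 min, in percent of the substrate charged

Fold this into one number, the spare share: one minus the ratio of substrate charge to reagent charge, times target plus twice side product. The last readings give 51.1% for beta and 1.00% for gamma. Side product's share of the two products reads 34.5% in beta and 21.5% in gamma. A straight line through these pairs starts at 21.2% and has the slope 0.260.

Line and count must agree for the flask, which gives side product 28.6%, target 71.4% and spare share 28.5%.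

Was one number enough? Two runs cannot test a line, and the number ignores time: gamma's target climbs from 65.7% to 74.6%. But our reckoned reagent demand for the flask, 0.0257 M, stays below its charge of 0.0360 M, so we expect substrate to be the limiting reagent there and take the flask as finished by 5.0 min.

The forecast, holding that “side product is therefore made only while substrate is being consumed”, gives 72.5% target and 27.5% side product, 1.1 percentage points below our side product.

The flask gives 69.9% target, crystals included, and 30.1% side product.

    substrate + reagent → target (k = 9.20 /M/s)
    crystals ⇌ target, rate k2*(cs2 - [target]) while solid is left; crystals form when [target] > cs2 (solubility = 1.70 mM, k = 2.80 /s)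
    substrate + 2 reagent → side product (k = 430 /M²/s)

Its reagent left at the end is 28%, against our spare share of 28.5%. For the neighbour with 0.061 M of reagent, the same line and count give side product 35.6% and spare share 55.5%; that neighbour holds 38.3% side product and 55% of its reagent.

(The data were generated by integration from invented constants, noise included.)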